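**Retrosynthetic overview**
1. The strategy rests on ring B (O1–C2–C3–C4–C4a–C8a). C2 is a ketone-level carbon bound to O1, CH3, the side chain and C3, and C3 is the α-carbon of the C4 aryl ketone. The C2–C3 bond is therefore the bond between an enol and an O1=C2 aryloxycarbenium ion.
2. The target comes from its C6 acetate / tertiary formate by cold methanolysis. That diester is cut at C2–C3 to an achiral aryl 1-alkylvinyl ether with an ortho acetyl group, and a confined chiral Brønsted acid closes ring B and sets C2.
3. The enol ether is cut at O1–C2 (Chan–Evans–Lam coupling) into 5-acetyl-2-bromo-4-hydroxyphenyl acetate and an α-alkylvinyl boronate.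
4. The phenol comes from 2-bromo-1,4-dimethoxybenzene (acylation, demethylation, selective acetylation). The boronate comes from methyl hex-5-ynoate (MeMgBr, α-selective hydroalumination/borylation, formylation). Esters are chosen because they cannot trap the cation and both cleave in cold K2CO3/MeOH.
5. Ring order: ring A (the arene) is bought, and ring B is the only ring formed (step 8).

Key step: step 8

Assumption: the sense of induction of the confined acid cannot be predicted for this new closure, so the enantiomer of the catalyst that gives the (S)-chromanone is used.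

**Step 1**
Reactants: 1 2-bromo-1,4-dimethoxybenzene
Product: 2 1-(4-bromo-2,5-dimethoxyphenyl)ethan-1-one
Conditions: AcCl, AlCl3, CH2Cl2, 0 °C to rt; then ice/aq HCl
Reagents that add atoms: acetyl chloride, CC(=O)Cl
Why: Friedel–Crafts acylation, in which the position para to bromine and ortho to the C4 methoxy group is the most activated unhindered site, so the acetyl group should enter there and fix the 1,2,4,5 pattern of ring A.

**Step 2**
Reactants: 2 1-(4-bromo-2,5-dimethoxyphenyl)ethan-1-one
Product: 3 1-(4-bromo-2,5-dihydroxyphenyl)ethan-1-one
Conditions: BBr3 (3 equiv), CH2Cl2, −78 °C to rt; then H2O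
Reagents that add atoms: none
Why: Lewis acid cleavage of aryl methyl ethers with BBr3 should remove both methyl groups, while the aryl bromide and the ketone are inert to the reagent.

**Step 3**
Reactants: 3 1-(4-bromo-2,5-dihydroxyphenyl)ethan-1-one
Product: 4 5-acetyl-2-bromo-4-hydroxyphenyl acetate
Conditions: Ac2O (1.05 equiv), pyridine, CH2Cl2, 0 °C
Reagents that add atoms: acetic anhydride, CC(=O)OC(C)=O
Why: Selective O-acylation, in which the hydroxyl ortho to the acetyl group is tied up in a strong hydrogen bond to the carbonyl oxygen, so one equivalent of Ac2O should acetylate only the free, more acidic hydroxyl next to bromine.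

**Step 4**
Reactants: 5 methyl hex-5-ynoate
Product: 7 2-methylhept-6-yn-2-ol, via hept-6-yn-2-one 6 (not isolated)
Conditions: MeMgBr (3.3 equiv), THF, 0 °C to rt; then H2O
Reagents that add atoms: methylmagnesium bromide, C[Mg]Br
Why: Double Grignard addition to an ester, in which the first equivalent is spent on the acetylenic C–H, the next two convert the ester through ketone 6 into the tertiary alkoxide, and water returns the terminal alkyne.

**Step 5**
Reactants: 7 2-methylhept-6-yn-2-ol
Product: 9 2-methyl-6-(4,4,5,5-tetramethyl-1,3,2-dioxaborolan-2-yl)hept-6-en-2-ol, via bis(diisobutylaluminium) vinylalane alkoxide 8 (not isolated)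
Conditions: iBu2AlH (1.05 equiv), THF, 0 °C; added to Ni(dppp)Cl2 (3 mol %)/iBu2AlH (1.3 equiv), THF, 0 °C to rt; then MeOBpin (3 equiv), 0 to 60 °C; then aq potassium sodium tartrate
Reagents that add atoms: 2-methoxy-4,4,5,5-tetramethyl-1,3,2-dioxaborolane (MeOBpin), COB1OC(C)(C)C(C)(C)O1
Why: Nickel-catalysed α-selective hydroalumination of a terminal alkyne followed by aluminium-to-boron exchange, in which the bidentate dppp ligand places aluminium on the internal carbon, the tertiary alcohol is masked in the flask as its aluminium alkoxide, and MeOBpin takes over the vinyl group with the 1,1-disubstituted alkene kept.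

**Step 6**
Reactants: 9 2-methyl-6-(4,4,5,5-tetramethyl-1,3,2-dioxaborolan-2-yl)hept-6-en-2-ol
Product: 10 2-methyl-6-(4,4,5,5-tetramethyl-1,3,2-dioxaborolan-2-yl)hept-6-en-2-yl formate
Conditions: HCO2H/Ac2O (premixed at 55 °C, then cooled), pyridine, CH2Cl2, 0 °C to rt
Reagents that add atoms: acetic formic anhydride, CC(=O)OC=O, made beforehand from formic acid, O=CO, and acetic anhydride, CC(=O)OC(C)=O
Why: O-formylation with a mixed anhydride, which transfers only its more electrophilic and unhindered formyl group, small enough to acylate a tertiary alcohol under pyridine buffering that also spares the vinyl boronate.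

**Step 7**
Reactants: 4 5-acetyl-2-bromo-4-hydroxyphenyl acetate; 10 2-methyl-6-(4,4,5,5-tetramethyl-1,3,2-dioxaborolan-2-yl)hept-6-en-2-yl formate (2 equiv)
Product: 11 5-acetyl-2-bromo-4-[(6-formyloxy-6-methylhept-1-en-2-yl)oxy]phenyl acetate
Conditions: Cu(OAc)2 (2 equiv), pyridine (5 equiv), 4 Å MS, CH2Cl2, dry air, rt; chromatography on Et3N-deactivated silica
Reagents that add atoms: none
Why: Chan–Evans–Lam O-alkenylation, in which transmetalation of the alkenyl boronate to the copper phenolate, oxidation to trivalent copper and C–O reductive elimination should give the aryl 1-alkylvinyl ether at room temperature, where aryl bromide, acetate and formate are inert and excess pyridine breaks up the copper chelate of the ortho-acyl phenolate.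

**Step 8**
Reactants: 11 5-acetyl-2-bromo-4-[(6-formyloxy-6-methylhept-1-en-2-yl)oxy]phenyl acetate
Product: 14 (S)-7-bromo-2-(4-formyloxy-4-methylpentyl)-2-methyl-4-oxochroman-6-yl acetate, via 4-methylene-1,3-benzodioxine enol acetal 12 (not isolated), via aryloxycarbenium enol cation 13 (not isolated)
Conditions: IDPi [imidodiphosphorimidate from two homochiral 3,3'-diaryl-BINOL units with P=N–SO2CF3 groups, aryl = 3,5-(CF3)2C6H3 as first choice] (5 mol %, enantiomer chosen for the configuration of 14), 4 Å MS, toluene (0.02 M), −40 °C; then Et3N
Reagents that add atoms: none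
Why: Proposed new method: the confined acid protonates the CH2 terminus of the aryl enol ether of 11 (this carbon becomes the C2 methyl group) and gives an O1=C2 aryloxycarbenium ion that stays paired with the chiral imidodiphosphorimidate anion. The ortho acetyl oxygen can cap this cation reversibly, which acidifies the acetyl CH3, so that proton loss to the anion gives the enol acetal 12, and reprotonation at its enol oxygen with C2–O cleavage delivers the enol/oxocarbenium pair 13 without a separate, slow ketone enolisation. The enol carbon C3 then attacks C2 and loss of the enol proton returns the acid, so ring B closes in a 6-(enolendo)-endo-trig mode, in which both the C3=C4 enol bond and the O1=C2 bond lie inside the new ring. The closest known reaction types are the Petasis–Ferrier rearrangement, in which a Lewis acid opens a 4-methylene-1,3-dioxane to an oxocarbenium/enolate pair that recloses to a tetrahydropyran-4-one, and confined Brønsted acid catalysis in which a protonated enol ether is trapped enantioselectively inside the ion pair; neither has been shown with an aryloxycarbenium ion, a ketone enol and a fully substituted carbon. The C2 stereocentre is set by the anion alone, which binds the enol O–H and must leave open only the face of C2 that places the small CH3 and the CH2 chain in different pockets, since 11 and 13 have no stereocentre and the ketal centre of 12 is erased on ionisation. The step needs C- over O-attack (O-capture is reversible, C–C formation is not), ring closure over oligomerisation or hydrolysis (ortho placement, high dilution, molecular sieves) and an inert side chain (the formate oxygen is not nucleophilic, whereas a free hydroxyl would close a tetrahydropyran ketal), and the low temperature keeps the tertiary formate from ionising.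

**Step 9**
Reactants: 14 (S)-7-bromo-2-(4-formyloxy-4-methylpentyl)-2-methyl-4-oxochroman-6-yl acetate
Product: 15 (S)-7-bromo-6-hydroxy-2-(4-hydroxy-4-methylpentyl)-2-methylchroman-4-one
Conditions: K2CO3 (3 equiv), MeOH, 0 °C; then AcOH to pH 6 at 0 °C
Reagents that add atoms: none
Why: Base-catalysed transesterification (Zemplén-type methanolysis), in which the activated aryl acetate and the tertiary formate (cleaved far faster than a tertiary acetate would be) should both cleave at 0 °C, and the C6 phenoxide formed at once makes O1 a poor leaving group, so the E1cB ring opening (retro-oxa-Michael) that would scramble C2 is held back.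

**Compound list**
1 | 2-bromo-1,4-dimethoxybenzene | COc1ccc(OC)c(Br)c1 | starting material
2 | 1-(4-bromo-2,5-dimethoxyphenyl)ethan-1-one | CC(=O)c1cc(OC)c(Br)cc1OC | intermediate
3 | 1-(4-bromo-2,5-dihydroxyphenyl)ethan-1-one | CC(=O)c1cc(O)c(Br)cc1O | intermediate
4 | 5-acetyl-2-bromo-4-hydroxyphenyl acetate | CC(=O)c1cc(OC(C)=O)c(Br)cc1O | intermediate
5 | methyl hex-5-ynoate | C#CCCCC(=O)OC | starting material
6 | hept-6-yn-2-one (not isolated) | C#CCCCC(C)=O | intermediate
7 | 2-methylhept-6-yn-2-ol | C#CCCCC(C)(C)O | intermediate
8 | diisobutylaluminium 6-(diisobutylalumanyl)-2-methylhept-6-en-2-olate (not isolated) | C=C(CCCC(C)(C)O[Al](CC(C)C)CC(C)C)[Al](CC(C)C)CC(C)C | intermediate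
9 | 2-methyl-6-(4,4,5,5-tetramethyl-1,3,2-dioxaborolan-2-yl)hept-6-en-2-ol | C=C(CCCC(C)(C)O)B1OC(C)(C)C(C)(C)O1 | intermediate
10 | 2-methyl-6-(4,4,5,5-tetramethyl-1,3,2-dioxaborolan-2-yl)hept-6-en-2-yl formate | C=C(CCCC(C)(C)OC=O)B1OC(C)(C)C(C)(C)O1 | intermediate
11 | 5-acetyl-2-bromo-4-[(6-formyloxy-6-methylhept-1-en-2-yl)oxy]phenyl acetate | CC(=O)c1cc(OC(C)=O)c(Br)cc1OC(=C)CCCC(C)(C)OC=O | intermediate
12 | 7-bromo-2-(4-formyloxy-4-methylpentyl)-2-methyl-4-methylene-4H-1,3-benzodioxin-6-yl acetate (racemic ketal centre, not isolated) | C=C1OC(C)(CCCC(C)(C)OC=O)Oc2cc(Br)c(OC(C)=O)cc21 | intermediate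
13 | aryloxycarbenium ion at C2 with the ortho 1-hydroxyvinyl (enol) group, paired with the IDPi anion (not isolated) | CC(CCCC(C)(C)OC=O)=[O+]c1cc(Br)c(OC(C)=O)cc1C(O)=C | intermediate
14 | (S)-7-bromo-2-(4-formyloxy-4-methylpentyl)-2-methyl-4-oxochroman-6-yl acetate | O=COC(C)(C)CCC[C@@]1(C)CC(=O)c2cc(OC(C)=O)c(Br)cc2O1 | intermediate
15 | (S)-7-bromo-6-hydroxy-2-(4-hydroxy-4-methylpentyl)-2-methylchroman-4-one | CC(C)(O)CCC[C@@]1(C)CC(=O)c2cc(O)c(Br)cc2O1 | target

**Total step count:** 9
**Longest linear sequence:** 6 steps (steps 1, 2, 3, 7, 8, 9; the boronate branch, steps 4 to 9, is equally long)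

**Steps most likely to fail**

**Step 8.** Several processes may defeat the closure:
- Facial discrimination between CH3 and the CH2 chain in the ion pair may be poor.
- Enol formation may be so slow that cationic oligomerisation or hydrolysis by traces of water wins.
- A closure of reversed polarity may intervene, in which the enol ether carbon attacks the acid-activated acetyl carbon and water is then lost.
- The tertiary formate may ionise under the strong acid.

The fallback uses known chemistry, sets out from 3 and 7, and comes back at 15. Markovnikov hydration of alkyne 7 (NaAuCl4 cat., aq MeOH, reflux) should give 6-hydroxy-6-methylheptan-2-one F1. Kabbe condensation of this ketone with 3 (pyrrolidine, MeOH, argon, rt to 50 °C; enamine aldol, dehydration, oxa-Michael closure) should give racemic 7-bromo-6-hydroxy-2-(4-hydroxy-4-methylpentyl)-2-methylchroman-4-one F2. Preparative chromatography on a chiral stationary phase (amylose tris(3,5-dimethylphenylcarbamate), supercritical CO2/MeOH) then separates 15. The unwanted antipode can be re-equilibrated with pyrrolidine and separated again.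

**Step 7.** Chelation of divalent copper by the ortho-acyl phenolate may slow transmetalation. Protodeboronation and homocoupling of the hindered boronate, or acetyl migration between the phenols, could then take over.

The fallback makes the C–O bond at an sp3 carbon and the alkene by elimination. It sets out from 4 and 7 and comes back at 11.
- Semihydrogenation of 7 (H2, Pd/CaCO3 poisoned with Pb(OAc)2, quinoline, EtOAc) should give 2-methylhept-6-en-2-ol F3.
- Formylation as in step 6 should give 2-methylhept-6-en-2-yl formate F4.
- Bromohydrin formation (NBS, acetone/H2O, 0 °C) should give racemic 7-bromo-6-hydroxy-2-methylheptan-2-yl formate F5.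
- Mitsunobu etherification with 4 (PPh3, DIAD, toluene, 0 °C to rt) should give racemic 5-acetyl-2-bromo-4-[(1-bromo-6-formyloxy-6-methylheptan-2-yl)oxy]phenyl acetate F6.
- E2 dehydrobromination (DBU, toluene, 80 °C) can only run towards the oxygen-bearing carbon and should give 11.

**Step 5.** The α-selectivity may be lost, the alkyne may be deprotonated instead of hydroaluminated, or the aluminium-to-boron transfer may stay incomplete beside the aluminium alkoxide.

The fallback sets out from 7 and comes back at 9. Hydration as above gives 6-hydroxy-6-methylheptan-2-one F1. Condensation with 2,4,6-triisopropylbenzenesulfonohydrazide (MeOH, rt) should give N'-(6-hydroxy-6-methylheptan-2-ylidene)-2,4,6-triisopropylbenzenesulfonohydrazide F7. The Shapiro reaction (n-BuLi, 3.3 equiv, THF/TMEDA, −78 to 0 °C) deprotonates on the methyl side and should give lithium 6-lithio-2-methylhept-6-en-2-olate F8. Trapping with iPrOBpin (−78 °C to rt, then aq NH4Cl) should give 9.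

**Further compounds**
F1 | step 8 | 6-hydroxy-6-methylheptan-2-one | CC(=O)CCCC(C)(C)O
F2 | step 8 | racemic 7-bromo-6-hydroxy-2-(4-hydroxy-4-methylpentyl)-2-methylchroman-4-one | CC(C)(O)CCCC1(C)CC(=O)c2cc(O)c(Br)cc2O1
F3 | step 7 | 2-methylhept-6-en-2-ol | C=CCCCC(C)(C)O
F4 | step 7 | 2-methylhept-6-en-2-yl formate | C=CCCCC(C)(C)OC=O
F5 | step 7 | racemic 7-bromo-6-hydroxy-2-methylheptan-2-yl formate | O=COC(C)(C)CCCC(O)CBr
F6 | step 7 | racemic 5-acetyl-2-bromo-4-[(1-bromo-6-formyloxy-6-methylheptan-2-yl)oxy]phenyl acetate | CC(=O)c1cc(OC(C)=O)c(Br)cc1OC(CBr)CCCC(C)(C)OC=O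
F7 | step 5 | N'-(6-hydroxy-6-methylheptan-2-ylidene)-2,4,6-triisopropylbenzenesulfonohydrazide | CC(CCCC(C)(C)O)=NNS(=O)(=O)c1c(C(C)C)cc(C(C)C)cc1C(C)C
F8 | step 5 | lithium 6-lithio-2-methylhept-6-en-2-olate | [Li]C(=C)CCCC(C)(C)O[Li]
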